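In the dihydropyranone ring (O1, C2=O, C3, C4, C5, C6) the carbinol carbon C6 is allylic to the exocyclic C7=C8 alkene. O1–C6 is therefore an allylic ester bond, and C5–C6 can be read as the former vinyl group of a 1,3-diene. Everything rests on an enantioselective palladium-catalysed Heck/Tsuji–Trost annulation. A (Z)-β-iodoacrylic acid bearing the homoprenyl chain adds to the terminal CH2 of an open-chain 2-(hydroxymethyl)-1,3-diene (C4–C5), and the resulting allylpalladium is captured by its own carboxylate (O1–C6). One operation builds the lactone ring and its only stereocentre from two achiral acyclic fragments. Acetylation and desilylation then finish the target.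

Key step: step 7

Assumption: the sense of induction of the phosphoramidite ligand in the annulation cannot be predicted with confidence, so the ligand antipode that gives the (R)-lactone is to be identified in a first run (both antipodes are commercial); the Z enynol starting material is taken to be purchasable as the pure Z isomer.

Step 1
Reactants: 1 5-bromo-2-methylpent-2-ene; 2 prop-2-yn-1-ol
Product: 5 (Z)-2-(iodomethylidene)-6-methylhept-5-en-1-ol, via homoprenylmagnesium bromide 3 (not isolated), via cyclic alkenylmagnesium alkoxide 4 (not isolated)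
Conditions: 1 (2.5 equiv), Mg, THF, reflux; then 2, CuI (10 mol %), THF, −10 °C to rt; then I2, THF, −10 °C; aq NH4Cl
Reagents that add atoms: iodine, II
Why: Copper-catalysed anti-carbomagnesiation of a propargylic alcohol, in which the magnesium alkoxide sends the homoprenyl group to C2 and holds magnesium on C3 inside the five-membered chelate 4, so that iodinolysis with retention should give only the isomer with iodine cis to CH2OH.

Step 2
Reactants: 5 (Z)-2-(iodomethylidene)-6-methylhept-5-en-1-ol
Product: 7 (Z)-2-(iodomethylidene)-6-methylhept-5-enoic acid, via iodo enal 6 (not isolated)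
Conditions: TEMPO (20 mol %), PhI(OAc)2 (2.2 equiv), MeCN/H2O 1:1, 0 °C to rt, dark
Reagents that add atoms: water, O
Why: TEMPO/PhI(OAc)2 oxidation of a primary allylic alcohol runs through the aldehyde hydrate to the acid under near-neutral conditions that should spare the vinyl iodide, the trisubstituted alkene and the Z geometry.

Step 3
Reactants: 2 prop-2-yn-1-ol; 8 vinylmagnesium bromide
Product: 10 (Z)-2-(iodomethylidene)but-3-en-1-ol, via cyclic dienylmagnesium alkoxide 9 (not isolated)
Conditions: 8 (2.5 equiv, 1 M in THF), CuI (10 mol %), THF, −10 °C to rt; then I2, THF, −10 °C; aq NH4Cl; used at once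
Reagents that add atoms: iodine, II
Why: The same alkoxide-directed anti-carbomagnesiation/iodinolysis places the vinyl group (future C5–C6) on C7 and iodine on C8 cis to CH2OH, which fixes the C7=C8 geometry of the target.

Step 4
Reactants: 11 (Z)-3-methylpent-2-en-4-yn-1-ol
Product: 12 (Z)-tert-butyldimethyl[(3-methylpent-2-en-4-yn-1-yl)oxy]silane
Conditions: TBSCl, imidazole, CH2Cl2, 0 °C to rt
Reagents that add atoms: tert-butyldimethylsilyl chloride, CC(C)(C)[Si](C)(C)Cl
Why: Imidazole-promoted silylation masks the alcohol that must end up free, so that the two primary allylic alcohols of the target stay distinguishable.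

Step 5
Reactants: 12 (Z)-tert-butyldimethyl[(3-methylpent-2-en-4-yn-1-yl)oxy]silane
Product: 13 (Z)-tert-butyldimethyl[(3-methylpenta-2,4-dien-1-yl)oxy]silane
Conditions: H2 (1 atm, 1 equiv uptake), Pd/CaCO3 poisoned with Pb(OAc)2 (Lindlar catalyst), quinoline, hexane, rt
Reagents that add atoms: none
Why: Lindlar semihydrogenation, in which the terminal alkyne binds the poisoned palladium surface far better than the diene product, so that uptake should stop at the vinyl group without touching the Z alkene.

Step 6
Reactants: 13 (Z)-tert-butyldimethyl[(3-methylpenta-2,4-dien-1-yl)oxy]silane; 10 (Z)-2-(iodomethylidene)but-3-en-1-ol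
Product: 15 (2Z,6Z)-8-(tert-butyldimethylsilyloxy)-2-ethenyl-6-methylocta-2,6-dien-1-ol, via homoallylic alkylborane 14 (not isolated)
Conditions: 13, 9-BBN-H (1.1 equiv), THF, 0 °C to rt; then 10, PdCl2(dppf)·CH2Cl2 (5 mol %), AsPh3 (10 mol %), aq K3PO4 (3 equiv), DMF, rt
Reagents that add atoms: none
Why: Hydroboration/B-alkyl Suzuki–Miyaura coupling, in which 9-BBN-H adds anti-Markovnikov to the only monosubstituted alkene and the alkenyl iodide couples with retention, so that the chain ends up cis to CH2OH and trans to the vinyl group.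

Step 7
Reactants: 7 (Z)-2-(iodomethylidene)-6-methylhept-5-enoic acid; 15 (2Z,6Z)-8-(tert-butyldimethylsilyloxy)-2-ethenyl-6-methylocta-2,6-dien-1-ol
Product: 17 (R)-6-[(2E,6Z)-8-(tert-butyldimethylsilyloxy)-1-hydroxy-6-methylocta-2,6-dien-2-yl]-3-(4-methylpent-3-en-1-yl)-5,6-dihydro-2H-pyran-2-one, via allylpalladium carboxylate 16 (not isolated)
Conditions: 7 (1 equiv), 15 (1.2 equiv), Pd2(dba)3·CHCl3 (2.5 mol %), BINOL-derived phosphoramidite with a bis(1-phenylethyl)amino group (11 mol %), Ag2CO3 (0.6 equiv), 1,4-dioxane, 50 °C, dark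
Reagents that add atoms: none
Why: Zerovalent palladium inserts into the C–I bond of 7 with retention, the alkenylpalladium carboxylate adds syn across the only monosubstituted alkene of 15 with carbon going to the CH2 terminus (C4–C5) and palladium to C6, where it is held as the η3-allyl complex 16 over C6–C7–C8, and the tethered carboxylate then closes O1–C6 and returns zerovalent palladium. The closest known reaction type is the Larock heteroannulation of 1,3-dienes (a Heck/Tsuji–Trost cascade), established for aryl and vinylic halides that carry OH, NHR or CO2H groups and known in ligand-controlled enantioselective form with halophenols and haloanilines on dienes and with iodo acids on allenes. The dihydropyranone ring closes in a 6-exo mode at the proximal allyl terminus C6, whereas attack at C8 would need an eight-membered ring. C6 is the only new stereocentre and is fixed by the chiral phosphoramidite in the face-selective carbopalladation of the vinyl group, the configuration being relayed stereospecifically through 16 into the C–O bond. The chain on C8 enters 16 in the syn position because of the geometry of 15, so C7=C8 keeps its geometry (the descriptor changes from 2Z to 2E only through the priority rules), and a π–σ–π slip at C8 would change the alkene geometry and C6 together and so give a separable isomer, not the enantiomer. Chemoselectivity rests on the inertness of the three trisubstituted alkenes to carbopalladation, on the Pd–C4 bond being trans to the homoprenyl chain (no intramolecular Heck closure), and on carrying a silyl ether and a free OH in place of the allylic acetate, which zerovalent palladium could ionise.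

Step 8
Reactants: 17 the hydroxy lactone from step 7
Product: 18 (R)-6-[(2E,6Z)-1-acetoxy-8-(tert-butyldimethylsilyloxy)-6-methylocta-2,6-dien-2-yl]-3-(4-methylpent-3-en-1-yl)-5,6-dihydro-2H-pyran-2-one
Conditions: Ac2O, pyridine, DMAP (5 mol %), CH2Cl2, 0 °C
Reagents that add atoms: acetic anhydride, CC(=O)OC(C)=O
Why: DMAP-catalysed acylation of the only free hydroxyl group, under conditions too mild to open the lactone or touch C6.

Step 9
Reactants: 18 the silyl-protected acetate from step 8
Product: 19 (R)-6-[(2E,6Z)-1-acetoxy-8-hydroxy-6-methylocta-2,6-dien-2-yl]-3-(4-methylpent-3-en-1-yl)-5,6-dihydro-2H-pyran-2-one (target)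
Conditions: HF·pyridine, pyridine, THF, 0 °C to rt
Reagents that add atoms: none
Why: Fluoride-mediated desilylation, in which buffered HF·pyridine should cleave the primary allylic TBS ether without harming the acetate, the lactone, the alkene geometries or the stereocentre.

Compound list
1 | 5-bromo-2-methylpent-2-ene (homoprenyl bromide) | CC(C)=CCCBr | starting material
2 | prop-2-yn-1-ol (propargyl alcohol) | C#CCO | starting material
3 | (4-methylpent-3-en-1-yl)magnesium bromide | CC(C)=CCC[Mg]Br | intermediate
4 | cyclic alkenylmagnesium alkoxide (five-membered O–Mg–CH=C–CH2 chelate bearing the homoprenyl group) | CC(C)=CCCC1=C[Mg]OC1 | intermediate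
5 | (Z)-2-(iodomethylidene)-6-methylhept-5-en-1-ol | OC/C(CCC=C(C)C)=C\I | intermediate
6 | (Z)-2-(iodomethylidene)-6-methylhept-5-enal | O=C/C(CCC=C(C)C)=C\I | intermediate
7 | (Z)-2-(iodomethylidene)-6-methylhept-5-enoic acid | OC(=O)/C(CCC=C(C)C)=C\I | intermediate
8 | vinylmagnesium bromide | C=C[Mg]Br | starting material
9 | cyclic dienylmagnesium alkoxide (five-membered O–Mg–CH=C–CH2 chelate bearing the vinyl group) | C=CC1=C[Mg]OC1 | intermediate
10 | (Z)-2-(iodomethylidene)but-3-en-1-ol | OC/C(C=C)=C\I | intermediate
11 | (Z)-3-methylpent-2-en-4-yn-1-ol | C#C/C(C)=C\CO | starting material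
12 | (Z)-tert-butyldimethyl[(3-methylpent-2-en-4-yn-1-yl)oxy]silane | C#C/C(C)=C\CO[Si](C)(C)C(C)(C)C | intermediate
13 | (Z)-tert-butyldimethyl[(3-methylpenta-2,4-dien-1-yl)oxy]silane | C=C/C(C)=C\CO[Si](C)(C)C(C)(C)C | intermediate
14 | 9-[(Z)-5-(tert-butyldimethylsilyloxy)-3-methylpent-3-en-1-yl]-9-borabicyclo[3.3.1]nonane | B1(CC/C(C)=C\CO[Si](C)(C)C(C)(C)C)C2CCCC1CCC2 | intermediate
15 | (2Z,6Z)-8-(tert-butyldimethylsilyloxy)-2-ethenyl-6-methylocta-2,6-dien-1-ol | OC/C(C=C)=C\CC/C(C)=C\CO[Si](C)(C)C(C)(C)C | intermediate
16 | allylpalladium carboxylate from 7 and 15, drawn as the C6-bound σ-allyl palladacycle, chiral ligand omitted | OC/C(=C\CC/C(C)=C\CO[Si](C)(C)C(C)(C)C)C1CC=C(CCC=C(C)C)C(=O)O[Pd]1 | intermediate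
17 | (R)-6-[(2E,6Z)-8-(tert-butyldimethylsilyloxy)-1-hydroxy-6-methylocta-2,6-dien-2-yl]-3-(4-methylpent-3-en-1-yl)-5,6-dihydro-2H-pyran-2-one | OC/C(=C\CC/C(C)=C\CO[Si](C)(C)C(C)(C)C)[C@H]1CC=C(CCC=C(C)C)C(=O)O1 | intermediate
18 | (R)-6-[(2E,6Z)-1-acetoxy-8-(tert-butyldimethylsilyloxy)-6-methylocta-2,6-dien-2-yl]-3-(4-methylpent-3-en-1-yl)-5,6-dihydro-2H-pyran-2-one | CC(=O)OC/C(=C\CC/C(C)=C\CO[Si](C)(C)C(C)(C)C)[C@H]1CC=C(CCC=C(C)C)C(=O)O1 | intermediate
19 | (R)-6-[(2E,6Z)-1-acetoxy-8-hydroxy-6-methylocta-2,6-dien-2-yl]-3-(4-methylpent-3-en-1-yl)-5,6-dihydro-2H-pyran-2-one | CC(=O)OC/C(=C\CC/C(C)=C\CO)[C@H]1CC=C(CCC=C(C)C)C(=O)O1 | target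

Total step count: 9. Longest linear sequence: 6 steps (steps 4, 5, 6, 7, 8, 9).

Steps most likely to fail

**Step 7.**
- What may go wrong: weak facial discrimination in the carbopalladation, or β-hydride loss from C5 of the allylpalladium outrunning the C–O closure.
- Change of approach: the ring is closed at C3=C4 by metathesis instead, and C6 is set by a reagent-controlled allylboration. The fallback sets out from 10, draws on 14 and 7, and comes back to the route at 18.
- Acetylation of 10 (Ac2O, pyridine) gives (Z)-2-(iodomethylidene)but-3-en-1-yl acetate F1.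
- Lemieux–Johnson cleavage of its vinyl group (OsO4 cat., NaIO4, 2,6-lutidine, dioxane/H2O) gives (E)-2-formyl-3-iodoprop-2-en-1-yl acetate F2. The iodoalkene is electron-poor and hindered and should be left alone.
- Brown allylation with (+)-Ipc2B(allyl) (Et2O, −78 °C, NaBO3 work-up) should give (2E,3R)-3-hydroxy-2-(iodomethylidene)hex-5-en-1-yl acetate F3. The (R) sense is expected by analogy with benzaldehyde and α-branched enals.
- B-alkyl Suzuki–Miyaura coupling with borane 14 under the conditions of step 6 gives (2E,6Z)-8-(tert-butyldimethylsilyloxy)-2-[(1R)-1-hydroxybut-3-en-1-yl]-6-methylocta-2,6-dien-1-yl acetate F4.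
- Formate hydrodeiodination of 7 (Pd(PPh3)4, HCO2H, Et3N, DMF) gives 6-methyl-2-methylidenehept-5-enoic acid F5.
- Steglich esterification of F4 with F5 (DCC, DMAP) gives (1R)-1-[(2E,6Z)-1-acetoxy-8-(tert-butyldimethylsilyloxy)-6-methylocta-2,6-dien-2-yl]but-3-en-1-yl 6-methyl-2-methylidenehept-5-enoate F6.
- Ring-closing metathesis with the second-generation Grubbs catalyst (CH2Cl2, reflux) gives 18.

**Step 3.**
- What may go wrong: sluggish addition of the sp2 Grignard reagent to the alkynyl alkoxide, and polymerisation or Diels–Alder dimerisation of the iodo diene during isolation.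
- Change of approach: the C7=C8 alkene is taken from a 1,2-dihaloalkene template, and both carbon substituents are brought in by site-selective cross-coupling, so that 10 is never made. The fallback sets out from 2 and comes back at 15.
- anti-Bromination of 2 (Br2, CH2Cl2, −78 °C) gives (E)-2,3-dibromoprop-2-en-1-ol F7.
- Its less hindered terminal C–Br bond, cis to CH2OH, should couple first with borane 14 (PdCl2(dppf)·CH2Cl2, aq K3PO4, DMF, rt). This gives (2E,6Z)-2-bromo-8-(tert-butyldimethylsilyloxy)-6-methylocta-2,6-dien-1-ol F8.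
- Stille coupling with tributyl(vinyl)stannane (Pd(PPh3)4, CuI, DMF) replaces the remaining bromide with retention and gives 15.

**Step 6.**
- What may go wrong: slow transmetalation of the alkylborane, so that the iodo diene is lost to protodeiodination or Heck-type oligomerisation in the basic aqueous medium.
- Change of approach: C8–C9 is made by acetylide alkylation, and the C7=C8 geometry by syn-hydrostannation of an alkyne. The fallback sets out from 14, uses 2, and comes back at 15.
- Oxidation of 14 (H2O2, NaOH) gives (Z)-5-(tert-butyldimethylsilyloxy)-3-methylpent-3-en-1-ol F9.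
- The Appel reaction (I2, PPh3, imidazole) gives (Z)-tert-butyl[(5-iodo-3-methylpent-2-en-1-yl)oxy]dimethylsilane F10.
- Alkylation of the dilithio salt of 2 (n-BuLi, 2 equiv, THF/DMPU, −78 °C to rt) gives (Z)-8-(tert-butyldimethylsilyloxy)-6-methyloct-6-en-2-yn-1-ol F11.
- Palladium-catalysed hydrostannation (Bu3SnH, PdCl2(PPh3)2, THF, 0 °C), with tin going to the carbon next to CH2OH, gives (2E,6Z)-8-(tert-butyldimethylsilyloxy)-6-methyl-2-(tributylstannyl)octa-2,6-dien-1-ol F12.
- Stille coupling with vinyl bromide (Pd2(dba)3, AsPh3, NMP) gives 15.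

Further compounds
F1 | step 7 | (Z)-2-(iodomethylidene)but-3-en-1-yl acetate | CC(=O)OC/C(C=C)=C\I
F2 | step 7 | (E)-2-formyl-3-iodoprop-2-en-1-yl acetate | CC(=O)OC/C(C=O)=C\I
F3 | step 7 | (2E,3R)-3-hydroxy-2-(iodomethylidene)hex-5-en-1-yl acetate | CC(=O)OC/C(=C\I)[C@H](O)CC=C
F4 | step 7 | (2E,6Z)-8-(tert-butyldimethylsilyloxy)-2-[(1R)-1-hydroxybut-3-en-1-yl]-6-methylocta-2,6-dien-1-yl acetate | CC(=O)OC/C(=C\CC/C(C)=C\CO[Si](C)(C)C(C)(C)C)[C@H](O)CC=C
F5 | step 7 | 6-methyl-2-methylidenehept-5-enoic acid | C=C(CCC=C(C)C)C(=O)O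
F6 | step 7 | (1R)-1-[(2E,6Z)-1-acetoxy-8-(tert-butyldimethylsilyloxy)-6-methylocta-2,6-dien-2-yl]but-3-en-1-yl 6-methyl-2-methylidenehept-5-enoate | CC(=O)OC/C(=C\CC/C(C)=C\CO[Si](C)(C)C(C)(C)C)[C@H](OC(=O)C(=C)CCC=C(C)C)CC=C
F7 | step 3 | (E)-2,3-dibromoprop-2-en-1-ol | OC/C(Br)=C\Br
F8 | step 3 | (2E,6Z)-2-bromo-8-(tert-butyldimethylsilyloxy)-6-methylocta-2,6-dien-1-ol | OC/C(Br)=C\CC/C(C)=C\CO[Si](C)(C)C(C)(C)C
F9 | step 6 | (Z)-5-(tert-butyldimethylsilyloxy)-3-methylpent-3-en-1-ol | OCC/C(C)=C\CO[Si](C)(C)C(C)(C)C
F10 | step 6 | (Z)-tert-butyl[(5-iodo-3-methylpent-2-en-1-yl)oxy]dimethylsilane | ICC/C(C)=C\CO[Si](C)(C)C(C)(C)C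
F11 | step 6 | (Z)-8-(tert-butyldimethylsilyloxy)-6-methyloct-6-en-2-yn-1-ol | OCC#CCC/C(C)=C\CO[Si](C)(C)C(C)(C)C
F12 | step 6 | (2E,6Z)-8-(tert-butyldimethylsilyloxy)-6-methyl-2-(tributylstannyl)octa-2,6-dien-1-ol | OC/C([Sn](CCCC)(CCCC)CCCC)=C\CC/C(C)=C\CO[Si](C)(C)C(C)(C)C
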